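The data stem from a simulated flask with made-up constants; the scatter is artificial.

In the summer run, the readings of Q stopped falling at 51% and 52%, so the Q gone stood near 48.0%, with X charged at 46.7% of the Q charged.

| flask | Q | X | G | Z | remark | time |
|---|---|---|---|---|---|---|
| winter | 0.20 mM | 0.14 mM | 40 µM | 0.50 µM | run made earlier |  |
| autumn | 0.20 mM | 0.14 mM | 40 µM | 0.75 µM | run made earlier |  |
| summer | 0.30 mM | 0.14 mM | 40 µM | 1 µM | run made earlier |  |
| flask | 0.20 mM | 0.140 mM | 40 µM | 1.0 µM |  | 20 min |

| run | time / min | D / % | Q / % |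
|---|---|---|---|
| winter | 2.00 | 15 | 79 |
| winter | 3.00 | 15 | 71 |
| winter | 5.00 | 26 | 63 |
| winter | 8.00 | 29 | 56 |
| winter | 12.0 | 30 | 48 |
| autumn | 2.00 | 21 | 70 |
| autumn | 3.00 | 26 | 67 |
| autumn | 5.00 | 32 | 58 |
| autumn | 8.00 | 36 | 48 |
| autumn | 12.0 | 33 | 44 |
| summer | 2.00 | 21 | 70 |
| summer | 3.00 | 26 | 66 |
| summer | 5.00 | 30 | 59 |
| summer | 8.00 | 28 | 51 |
| summer | 12.0 | 26 | 52 |

(each reading ± 1.5 percentage points)

- reactions considered so far: Q + G <-> G + E; X + Z + E -> Z + D; D -> J

- time, not beyond 20 min, at which the flask holds most D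
- the amount of D, in percent of the Q charged, at that time
- the first time at which D reaches 27%, in the same percent, in min

By the steps considered, each X used put one Q into D, and D went on to J. In the flask, X was the limiting reagent. I took X charged over Q charged, 70.0%, and called it the X ceiling: D plus J should stand at that ceiling times the part of X used. The highest D reading in autumn, 36%, was about half of the same ceiling. So I expected D in the flask to reach its peak with X still present.

The forecast held that “its times should be about 0.75 of autumn's”. It gave 38% at 6.5 min, with the asked amount reached at 2.4 min. The flask gave 38.5% at 8.45 min and reached the asked amount at 2.63 min, so its peak came later than forecast.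

    Q + G ⇌ G + E (K = 0.110, k = 8300 M⁻¹ s⁻¹)
    X + Z + E → Z + D (k = 2.10 × 10⁸ M⁻² s⁻¹)
    D → J (k = 9.20 × 10⁻⁴ s⁻¹)

Half of the turnover of X up to 20.0 min was done by 3.06 min, and at 8.45 min the flask still had 25.5% of its X, with D plus J at 52.2% against 52.2% from the ceiling. By 20.0 min the flask had 7.98% of its X left, and D was made more slowly than it drained, at 0.313 of that rate. The neighbour with 0.0017 mM of Z ended with 2.50% of its X, and its D plus J stood at 68.2% against 68.2% from the ceiling.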